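**Retrosynthetic overview** (prostanoid numbering: C1 ester carbon, C4 and C12 the acetoxy carbons, C9 the ring ketone, C20 the chain end)
1. The C12 acetate and the C7=C8 alkene are made last: aldol addition of the C8 enolate of a 4-hydroxycyclopent-2-enone (C8–C20) to a (4R,5Z)-enal (C1–C7), then acetylative elimination.
2. The only ring, the cyclopentenone, is formed once, in the key step, which makes C8–C12 and C10=C11 in one flask: a β-ketophosphonate acting as acetone 1,3-dianion (C8–C9–C10) is joined to a 2-oxoaldehyde (C11–C20) whose aldehyde is masked as a chiral aminal.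
3. Enabling feature: in the ring the ketone C9 sits between two α-carbons, C8 and C10, and the other two ring atoms, C11 (sp2 CH, aldehyde level) and C12 (oxygen-bearing quaternary carbon, ketone level), are neighbours; C12–O is β to C9 through C8 (aldol retron) and C10=C11 is α,β to C9 (olefination retron).
4. Stereocontrol: C12 from the aminal auxiliary through a temporary stereocentre at C11 that vanishes in the olefination; C4 by asymmetric transfer hydrogenation of an ynone; the 14Z,17Z diene from a commercial dienol; 5Z by semi-hydrogenation.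

Key step: step 5

Remark: (3Z,6Z)-nona-3,6-dien-1-ol and 2-(anilinomethyl)pyrrolidine are taken as commercial, and the aminal of step 4 is assumed to form as the convex-face diastereomer, on which the facial argument of step 5 rests.

**Step 1**
Reactants: 1 (3Z,6Z)-nona-3,6-dien-1-ol
Product: 2 (3Z,6Z)-nona-3,6-dienoic acid
Conditions: CrO3, aq. H2SO4, acetone, –10 °C
Reagents that add atoms: water, O
Why: Jones oxidation of a primary homoallylic alcohol to the acid under acidic conditions, which should leave the skipped Z,Z-diene unconjugated; no stereocentre is formed.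

**Step 2**
Reactants: 2 (3Z,6Z)-nona-3,6-dienoic acid
Product: 4 (4Z,7Z)-1-diazodeca-4,7-dien-2-one, via acid chloride 3 (not isolated)
Conditions: (COCl)2, cat. DMF, CH2Cl2, 0 °C; then CH2N2 (excess), Et2O, 0 °C
Reagents that add atoms: diazomethane, C=[N+]=[N-]
Why: Acylation of diazomethane by the acid chloride (first stage of an Arndt–Eistert sequence) should give the diazoketone with no base stronger than diazomethane present, so the β,γ-alkene should stay in place.

**Step 3**
Reactants: 4 (4Z,7Z)-1-diazodeca-4,7-dien-2-one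
Product: 5 (4Z,7Z)-2-oxodeca-4,7-dienal (used crude)
Conditions: dimethyldioxirane (1.0 equiv), acetone/CH2Cl2, –40 to 0 °C
Reagents that add atoms: dimethyldioxirane, CC1(C)OO1
Why: Oxygen transfer from the dioxirane to the nucleophilic diazo carbon with loss of N2 is a known route from diazoketones to 2-oxoaldehydes and should outrun epoxidation of the unactivated Z-alkenes at low temperature under neutral conditions.

**Step 4**
Reactants: 5 (4Z,7Z)-2-oxodeca-4,7-dienal; 6 2-(anilinomethyl)pyrrolidine (the enantiomer that delivers (R)-11 in step 5)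
Product: 7 (3Z,6Z)-1-(3-phenyl-1,3-diazabicyclo[3.3.0]octan-2-yl)nona-3,6-dien-1-one (acyl group on the convex face, cis to the ring-fusion hydrogen)
Conditions: MgSO4, CH2Cl2, rt
Reagents that add atoms: none
Why: Aminal formation of the 1,2-diamine at the aldehyde carbonyl of a 2-oxoaldehyde; under thermodynamic control the acyl group should take the convex face of the cis-fused bicycle, which fixes the temporary stereocentre at the aminal carbon.

**Step 5**
Reactants: 7 keto aminal (as above); 8 dimethyl (2-oxopropyl)phosphonate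
Product: 11 (4R)-4-hydroxy-4-[(2Z,5Z)-octa-2,5-dien-1-yl]cyclopent-2-en-1-one, via aldol adduct 9 (not isolated), via hydroxy aldehyde 10 (not isolated)
Conditions: 8, NaH, THF, 0 °C, then n-BuLi, –78 °C; MgBr2·OEt2, then 7, –78 °C; 2% aq. HCl, Et2O, 0 °C, aqueous layer (auxiliary) removed; organic layer, aq. K2CO3, rt
Reagents that add atoms: none
Why: The 1,3-dianion of 8 (phosphonate carbon C10 and methyl carbon C8 deprotonated) should add through its more basic C8 terminus to the C12 ketone of 7 (aldol addition), dilute acid then frees the C11 aldehyde from the aminal, and K2CO3 starts an intramolecular Horner–Wadsworth–Emmons olefination between C10 and C11 with loss of dimethyl phosphate. The closest known reaction types are the chelation-controlled addition of organomagnesium reagents to 2-acyl aminals of this diamine, the γ-selective reaction of β-ketophosphonate dianions with carbonyl compounds and the cyclopentenone synthesis from 2,5-dioxoalkylphosphonates. The ring closes in the olefination, a five-membered closure in which the new alkene can only be cis, so the sequence amounts to a formal [3+2] annulation of an acetone 1,3-dianion with a 2-oxoaldehyde. C12 is set in the addition by the auxiliary: Mg should bridge the ketone oxygen and the bridgehead nitrogen on the convex face, the N-phenyl nitrogen blocks one face of the chelate and C8 should attack from the side of the aminal C–H (Re face, with an auxiliary of the appropriate hand), giving (R)-9 and hence (R)-11, which has the spatial arrangement of the 12S centre of the target (the descriptor changes later only because C8 becomes sp2); the aminal stereocentre disappears when C11 becomes sp2. The step needs addition to win over deprotonation of the allylic C13–H2 of 7, which chelate activation of the ketone, the magnesium counter-ion and –78 °C should secure, and it needs the alkene at C10=C11 without loss of the C12 oxygen, which the phosphonate secures because only C10 carries the leaving phosphorus.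

**Step 6**
Reactants: 12 methyl 4-chloro-4-oxobutanoate; 13 3,3-diethoxyprop-1-yne
Product: 14 methyl 7,7-diethoxy-4-oxohept-5-ynoate
Conditions: PdCl2(PPh3)2 (cat.), CuI (cat.), Et3N, THF, rt
Reagents that add atoms: none
Why: Acyl Sonogashira coupling of the acid chloride with the terminal alkyne gives the ynone; ester and acetal are inert and no stereocentre is formed.

**Step 7**
Reactants: 14 methyl 7,7-diethoxy-4-oxohept-5-ynoate
Product: 15 methyl (4R)-7,7-diethoxy-4-hydroxyhept-5-ynoate
Conditions: Ru[(R,R)-TsDPEN](p-cymene) (cat.), i-PrOH, rt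
Reagents that add atoms: none
Why: Asymmetric transfer hydrogenation of an alkynyl ketone (Noyori type) in which the alkyne takes the place of the aryl group in the CH/π-controlled transition state, so the (R,R)-catalyst should give the (R)-propargylic alcohol and set C4.

**Step 8**
Reactants: 15 methyl (4R)-7,7-diethoxy-4-hydroxyhept-5-ynoate
Product: 16 methyl (4R)-4-acetoxy-7,7-diethoxyhept-5-ynoate
Conditions: Ac2O, pyridine, cat. DMAP, CH2Cl2, 0 °C
Reagents that add atoms: acetic anhydride, CC(=O)OC(C)=O
Why: Standard acylation of the secondary alcohol, run directly on the crude alcohol so that lactonisation of the γ-hydroxy ester cannot compete; C4 is untouched.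

**Step 9**
Reactants: 16 methyl (4R)-4-acetoxy-7,7-diethoxyhept-5-ynoate
Product: 17 methyl (4R,5Z)-4-acetoxy-7,7-diethoxyhept-5-enoate
Conditions: H2 (1 atm), Pd/CaCO3 poisoned with Pb(OAc)2, quinoline, EtOAc, rt
Reagents that add atoms: none
Why: Lindlar-type semi-hydrogenation adds H2 syn to the alkyne and should stop at the 5Z alkene; the stereocentre at C4 is not affected.

**Step 10**
Reactants: 17 methyl (4R,5Z)-4-acetoxy-7,7-diethoxyhept-5-enoate
Product: 18 methyl (4R,5Z)-4-acetoxy-7-oxohept-5-enoate (used at once)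
Conditions: SiO2, 10% aq. oxalic acid, CH2Cl2, rt
Reagents that add atoms: water, O
Why: Mild heterogeneous acid hydrolysis of the diethyl acetal should free the Z-enal without Z to E isomerisation or loss of the allylic acetate.

**Step 11**
Reactants: 11 (4R)-4-hydroxy-4-[(2Z,5Z)-octa-2,5-dien-1-yl]cyclopent-2-en-1-one; 18 methyl (4R,5Z)-4-acetoxy-7-oxohept-5-enoate
Product: 19 methyl (4R,5Z)-4-acetoxy-7-hydroxy-7-[(2S)-2-hydroxy-2-[(2Z,5Z)-octa-2,5-dien-1-yl]-5-oxocyclopent-3-en-1-yl]hept-5-enoate (mixture at C7 and C8)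
Conditions: LDA (LiN(i-Pr)2, 2.2 equiv), THF, –78 °C; then 18, –78 °C; aq. NH4Cl
Reagents that add atoms: none
Why: Kinetic deprotonation of the alkoxide of 11 at C8, its only enolisable position, gives a cross-conjugated dienolate that should add 1,2 to the enal (aldol addition); the new C7 and C8 stereocentres are not controlled and both disappear in step 12, and C12 is not touched.

**Step 12**
Reactants: 19 aldol adduct (as above)
Product: 22 17,18-dehydroclavulone I, via C7 acetate 20 (not isolated), via hydroxy dienone 21 (not isolated)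
Conditions: Ac2O (excess), DMAP, Et3N, CH2Cl2, 0 °C to rt
Reagents that add atoms: acetic anhydride, CC(=O)OC(C)=O
Why: Acetylation of the C7 alcohol followed by E1cB loss of acetate should give the C7=C8 alkene with the E geometry usual for 2-alkylidenecyclopentanones (loss of the C12 oxygen instead would give an antiaromatic cyclopentadienone), and DMAP-catalysed acylation (Steglich type) of the tertiary allylic alcohol then completes the target without touching C12 or C4.

**Compound list**
1 | (3Z,6Z)-nona-3,6-dien-1-ol | CC/C=C\C/C=C\CCO | starting material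
2 | (3Z,6Z)-nona-3,6-dienoic acid | CC/C=C\C/C=C\CC(=O)O | intermediate
3 | (3Z,6Z)-nona-3,6-dienoyl chloride | CC/C=C\C/C=C\CC(=O)Cl | intermediate
4 | (4Z,7Z)-1-diazodeca-4,7-dien-2-one | CC/C=C\C/C=C\CC(=O)C=[N+]=[N-] | intermediate
5 | (4Z,7Z)-2-oxodeca-4,7-dienal | CC/C=C\C/C=C\CC(=O)C=O | intermediate
6 | 2-(anilinomethyl)pyrrolidine (one enantiomer; auxiliary stereochemistry not shown here or in 7, 9 and F1) | c1ccc(cc1)NCC1CCCN1 | starting material
7 | (3Z,6Z)-1-(3-phenyl-1,3-diazabicyclo[3.3.0]octan-2-yl)nona-3,6-dien-1-one (convex-face aminal) | CC/C=C\C/C=C\CC(=O)C1N(c2ccccc2)CC2CCCN12 | intermediate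
8 | dimethyl (2-oxopropyl)phosphonate | CC(=O)CP(=O)(OC)OC | starting material
9 | dimethyl [(4R,6Z,9Z)-4-hydroxy-2-oxo-4-(3-phenyl-1,3-diazabicyclo[3.3.0]octan-2-yl)dodeca-6,9-dien-1-yl]phosphonate (convex-face aminal) | CC/C=C\C/C=C\C[C@](CC(=O)CP(=O)(OC)OC)(O)C1N(c2ccccc2)CC2CCCN12 | intermediate
10 | dimethyl [(4R,6Z,9Z)-4-formyl-4-hydroxy-2-oxododeca-6,9-dien-1-yl]phosphonate | CC/C=C\C/C=C\C[C@](CC(=O)CP(=O)(OC)OC)(O)C=O | intermediate
11 | (4R)-4-hydroxy-4-[(2Z,5Z)-octa-2,5-dien-1-yl]cyclopent-2-en-1-one | CC/C=C\C/C=C\C[C@]1(O)C=CC(=O)C1 | intermediate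
12 | methyl 4-chloro-4-oxobutanoate | COC(=O)CCC(=O)Cl | starting material
13 | 3,3-diethoxyprop-1-yne | C#CC(OCC)OCC | starting material
14 | methyl 7,7-diethoxy-4-oxohept-5-ynoate | COC(=O)CCC(=O)C#CC(OCC)OCC | intermediate
15 | methyl (4R)-7,7-diethoxy-4-hydroxyhept-5-ynoate | COC(=O)CC[C@@H](O)C#CC(OCC)OCC | intermediate
16 | methyl (4R)-4-acetoxy-7,7-diethoxyhept-5-ynoate | COC(=O)CC[C@@H](OC(C)=O)C#CC(OCC)OCC | intermediate
17 | methyl (4R,5Z)-4-acetoxy-7,7-diethoxyhept-5-enoate | COC(=O)CC[C@@H](OC(C)=O)/C=C\C(OCC)OCC | intermediate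
18 | methyl (4R,5Z)-4-acetoxy-7-oxohept-5-enoate | COC(=O)CC[C@@H](OC(C)=O)/C=C\C=O | intermediate
19 | methyl (4R,5Z)-4-acetoxy-7-hydroxy-7-[(2S)-2-hydroxy-2-[(2Z,5Z)-octa-2,5-dien-1-yl]-5-oxocyclopent-3-en-1-yl]hept-5-enoate (mixture at C7 and C8) | CC/C=C\C/C=C\C[C@]1(O)C=CC(=O)C1C(O)/C=C\[C@@H](CCC(=O)OC)OC(C)=O | intermediate
20 | methyl (4R,5Z)-4,7-diacetoxy-7-[(2S)-2-hydroxy-2-[(2Z,5Z)-octa-2,5-dien-1-yl]-5-oxocyclopent-3-en-1-yl]hept-5-enoate (mixture at C7 and C8) | CC/C=C\C/C=C\C[C@]1(O)C=CC(=O)C1C(OC(C)=O)/C=C\[C@@H](CCC(=O)OC)OC(C)=O | intermediate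
21 | methyl (4R,5Z,7E)-4-acetoxy-7-[(2S)-2-hydroxy-2-[(2Z,5Z)-octa-2,5-dien-1-yl]-5-oxocyclopent-3-en-1-ylidene]hept-5-enoate | CC/C=C\C/C=C\C[C@]1(O)C=CC(=O)/C1=C/C=C\[C@@H](CCC(=O)OC)OC(C)=O | intermediate
22 | 17,18-dehydroclavulone I, methyl (4R,5Z,7E)-4-acetoxy-7-[(2S)-2-acetoxy-2-[(2Z,5Z)-octa-2,5-dien-1-yl]-5-oxocyclopent-3-en-1-ylidene]hept-5-enoate | CC/C=C\C/C=C\C[C@]1(OC(C)=O)C=CC(=O)/C1=C/C=C\[C@@H](CCC(=O)OC)OC(C)=O | target

**Step count and risks**
Total steps: 12. Longest linear sequence: 7 steps (steps 1–5, 11, 12 from 1; equally steps 6–12 from 12).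

Steps most likely to fail:

1. Step 5. The basic dianion may deprotonate the doubly activated allylic C13–H2 of 7 instead of adding, which would move the C14 alkene into conjugation, and an enolate-type magnesium nucleophile may sit less cleanly in the chelate than a simple Grignard reagent, eroding facial selectivity. The fallback sets out from 7 and returns at 11. The C3 unit is brought in as a non-basic allyl Grignard reagent, the best-precedented nucleophile class for this aminal, and the ketone and the ring are made afterwards. CH2=CHCH2MgBr (Et2O, –78 °C) should give, through the same chelate, the allyl carbinol aminal F1. 2% aq. HCl frees the hydroxy aldehyde F2. Tsuji–Wacker oxidation of the terminal alkene (PdCl2, CuCl, O2, DMF/H2O) should give the methyl ketone F3. Pyrrolidinium acetate then closes the ring by intramolecular aldol condensation through the enamine of the methyl ketone and the iminium ion of the aldehyde, which places the alkene at C10=C11 and gives 11.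

2. Step 3. Oxygen transfer may not stop at the diazo carbon (epoxidation of the skipped diene), and the free 2-oxoaldehyde may hydrate or oligomerise on concentration. The fallback sets out from 1 and returns at 5. C11 is introduced as a formyl-anion equivalent and no diazo compound or dioxirane is used. Dess–Martin oxidation (NaHCO3, CH2Cl2, 0 °C) gives (3Z,6Z)-nona-3,6-dienal F4. Addition of LiCH(OEt)2 (from Bu3SnCH(OEt)2 and n-BuLi, THF, –78 °C) gives the hydroxy acetal F5. A second Dess–Martin oxidation gives the keto acetal F6. Hydrolysis with aqueous formic acid in pentane at 0 °C should give 5.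

3. Step 12. Reversible conjugate addition of the amine bases to the cross-conjugated dienone during the slow tertiary acetylation may isomerise the 5Z alkene to 5E and scramble C7=C8. The fallback sets out from 16 and 11 and returns at 22. C5–C6 is carried as an alkyne through the base-mediated steps and the Z alkene is made last. Acetal hydrolysis of 16 (SiO2, aq. oxalic acid) gives the ynal F7. Aldol addition of the dilithio derivative of 11 (LDA, THF, –78 °C) gives the ynol F8. Ac2O/DMAP/Et3N should give, through the C7 acetate F9 and the hydroxy enynone F10, the enynone diacetate F11. Semi-hydrogenation (H2, Pd/CaCO3 poisoned with Pb(OAc)2, quinoline) then gives 22.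

**Further compounds**
F1 | step 5 | (4S,6Z,9Z)-4-(3-phenyl-1,3-diazabicyclo[3.3.0]octan-2-yl)dodeca-1,6,9-trien-4-ol (convex-face aminal) | CC/C=C\C/C=C\C[C@](CC=C)(O)C1N(c2ccccc2)CC2CCCN12
F2 | step 5 | (2S,4Z,7Z)-2-hydroxy-2-(prop-2-en-1-yl)deca-4,7-dienal | CC/C=C\C/C=C\C[C@](CC=C)(O)C=O
F3 | step 5 | (2R,4Z,7Z)-2-hydroxy-2-(2-oxopropyl)deca-4,7-dienal | CC/C=C\C/C=C\C[C@](CC(C)=O)(O)C=O
F4 | step 3 | (3Z,6Z)-nona-3,6-dienal | CC/C=C\C/C=C\CC=O
F5 | step 3 | (4Z,7Z)-1,1-diethoxydeca-4,7-dien-2-ol (racemic) | CC/C=C\C/C=C\CC(O)C(OCC)OCC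
F6 | step 3 | (4Z,7Z)-1,1-diethoxydeca-4,7-dien-2-one | CC/C=C\C/C=C\CC(=O)C(OCC)OCC
F7 | step 12 | methyl (4R)-4-acetoxy-7-oxohept-5-ynoate | COC(=O)CC[C@@H](OC(C)=O)C#CC=O
F8 | step 12 | methyl (4R)-4-acetoxy-7-hydroxy-7-[(2S)-2-hydroxy-2-[(2Z,5Z)-octa-2,5-dien-1-yl]-5-oxocyclopent-3-en-1-yl]hept-5-ynoate | CC/C=C\C/C=C\C[C@]1(O)C=CC(=O)C1C(O)C#C[C@@H](CCC(=O)OC)OC(C)=O
F9 | step 12 | methyl (4R)-4,7-diacetoxy-7-[(2S)-2-hydroxy-2-[(2Z,5Z)-octa-2,5-dien-1-yl]-5-oxocyclopent-3-en-1-yl]hept-5-ynoate | CC/C=C\C/C=C\C[C@]1(O)C=CC(=O)C1C(OC(C)=O)C#C[C@@H](CCC(=O)OC)OC(C)=O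
F10 | step 12 | methyl (4R,7E)-4-acetoxy-7-[(2S)-2-hydroxy-2-[(2Z,5Z)-octa-2,5-dien-1-yl]-5-oxocyclopent-3-en-1-ylidene]hept-5-ynoate | CC/C=C\C/C=C\C[C@]1(O)C=CC(=O)/C1=C/C#C[C@@H](CCC(=O)OC)OC(C)=O
F11 | step 12 | methyl (4R,7E)-4-acetoxy-7-[(2S)-2-acetoxy-2-[(2Z,5Z)-octa-2,5-dien-1-yl]-5-oxocyclopent-3-en-1-ylidene]hept-5-ynoate | CC/C=C\C/C=C\C[C@]1(OC(C)=O)C=CC(=O)/C1=C/C#C[C@@H](CCC(=O)OC)OC(C)=O
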